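**Plan**

1. Cuts: C8=C17 (ketone methylenation) and the C8 oxygen (allylic oxidation) come off first. C4–C5 is then cut by a retro-Ireland–Claisen step that reopens ring A to a bridged ten-membered lactone (C19 acyl on the C7 oxygen, C5=C6). After that come C19–O (lactonisation), C2–C3 (cross-metathesis), C10–C1 (enolate allylation) and C9–C11 (conjugate addition).
2. Forward order: the C11–C15 chain is joined at C9 to 2-methylcyclohexenone (the future ring B) and C10 is allylated in the same flask. The arm is extended to C19, ring B is transposed to the 5-en-7-ol, and the lactone is closed and then contracted, so ring A arises last. C8 is then oxidised and methylenated.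
3. Enabling feature: rings A and B are cis-fused and the C19 carboxyl on C4 is cis to C6. C4, C1 and an oxygen on C7 can therefore all sit on one face of ring B, so the acyl unit C19–C4 can be passed from O–C7 to C5 across that face while C1–C3 hold C4 to C10.
4. Stereochemistry: C13 comes from the (R)-monoester and C9 from a ligand-controlled copper-catalysed conjugate addition. C10 is set by allylation anti to the C9 chain, and C7 by epoxidation anti to the C9 chain, carried through a Wharton transposition. C5 and C4 come from the suprafacial, tether-bound [3,3] shift.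

Key step: step 11

Remarks on the chemistry:
- Labdane numbering is used for locants (rings C1–C10, chain C11–C16, C17 methylidene, C18 and C19 on C4, C20 on C10).
- C4 is carried as both epimers from compound 9 to compound 17 and is drawn without configuration there, because it becomes trigonal in step 11.
- The sense of induction in step 4 is assumed to follow that of cyclohex-2-enone with this ligand class; if it does not, the antipodal ligand is used.
- In step 4 the (trimethylsilyl)methyl group on zinc is assumed to stay on the metal, so that only the functionalised alkyl group is transferred.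

**Route**

Step 1
Reactants: 1 methyl hydrogen (R)-3-methylglutarate
Product: 2 methyl (3R)-5-hydroxy-3-methylpentanoate
Conditions: BH3·SMe2, THF, 0 °C to rt; MeOH, then aqueous work-up; used at once
Reagents that add atoms: none
Why: Chemoselective borane reduction takes the free carboxylic acid much faster than the methyl ester, C13 is not touched, and immediate use avoids lactonisation of the hydroxy ester.

Step 2
Reactants: 2 methyl (3R)-5-hydroxy-3-methylpentanoate
Product: 3 methyl (3S)-5-iodo-3-methylpentanoate
Conditions: I2, PPh3, imidazole, CH2Cl2, 0 °C to rt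
Reagents that add atoms: iodine, II
Why: Appel-type iodination displaces the alkoxyphosphonium group by SN2 at a primary, non-stereogenic carbon, so C13 keeps its geometry and only its descriptor changes.

Step 3
Reactants: 3 methyl (3S)-5-iodo-3-methylpentanoate
Product: 5 [(3S)-5-methoxy-3-methyl-5-oxopentyl][(trimethylsilyl)methyl]zinc, via alkylzinc iodide 4 (not isolated)
Conditions: Zn dust (activated with BrCH2CH2Br and Me3SiCl), THF, 40 °C; solution decanted from excess Zn; Me3SiCH2Li (pentane, 1.0 equiv), −78 to 0 °C; solvents removed in vacuo, residue taken up in toluene and filtered from LiI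
Reagents that add atoms: zinc, [Zn]; (trimethylsilyl)methyllithium, [Li]C[Si](C)(C)C
Why: Direct insertion of activated zinc into a primary alkyl iodide tolerates the ester, and transmetallation of the alkylzinc iodide with Me3SiCH2Li at low temperature, which is much faster than addition to the ester, gives the mixed diorganozinc whose silylmethyl group acts as a non-transferable ligand, so every molecule of the chain remains available for transfer; no stereocentre is involved.

Step 4
Reactants: 5 [(3S)-5-methoxy-3-methyl-5-oxopentyl][(trimethylsilyl)methyl]zinc; 6 2-methylcyclohex-2-en-1-one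
Product: 8 methyl (3R)-3-methyl-5-[(1S,2S)-2-methyl-3-oxo-2-(prop-2-en-1-yl)cyclohexyl]pentanoate, via zinc enolate 7 (not isolated)
Conditions: 5 (1.3 equiv), Cu(OTf)2 (2 mol%), (R,S,S)-phosphoramidite from 1,1'-bi-2-naphthol and bis(1-phenylethyl)amine (4 mol%), toluene, −30 to 0 °C; then Pd(PPh3)4 (4 mol%), allyl acetate, 0 °C to rt; aq. HCl
Reagents that add atoms: allyl acetate, C=CCOC(C)=O
Why: Copper-catalysed asymmetric conjugate addition of a diorganozinc to an α-substituted cyclohexenone sets C9 under ligand control while the (trimethylsilyl)methyl group stays on zinc, and zerovalent-palladium-catalysed allylation of the regiodefined zinc enolate (tandem conjugate addition–enolate allylation) should occur anti to the C9 chain, placing the C10 methyl cis to the chain.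

Step 5
Reactants: 8 methyl (3R)-3-methyl-5-[(1S,2S)-2-methyl-3-oxo-2-(prop-2-en-1-yl)cyclohexyl]pentanoate; 9 2-methylbut-3-enoic acid (racemic)
Product: 10 (3E)-5-[(1S,2S)-2-[(3R)-5-methoxy-3-methyl-5-oxopentyl]-1-methyl-6-oxocyclohexyl]-2-methylpent-3-enoic acid (C4 epimers; some Z isomer)
Conditions: second-generation Hoveyda–Grubbs catalyst RuCl2(H2IMes)(=CH-C6H4-2-O-i-Pr) (5 mol%), 9 (4 equiv), 1,4-benzoquinone (10 mol%), CH2Cl2, 40 °C
Reagents that add atoms: none
Why: Olefin cross-metathesis joins the terminal allyl carbon C2 to C3 of the acid with loss of ethene; benzoquinone holds back double-bond migration, and the E/Z and C4 mixtures do not matter.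

Step 6
Reactants: 10 (3E)-5-[(1S,2S)-2-[(3R)-5-methoxy-3-methyl-5-oxopentyl]-1-methyl-6-oxocyclohexyl]-2-methylpent-3-enoic acid
Product: 11 5-[(1S,2S)-2-[(3R)-5-methoxy-3-methyl-5-oxopentyl]-1-methyl-6-oxocyclohexyl]-2-methylpentanoic acid (C4 epimers)
Conditions: H2 (1 atm), Pd/C, EtOAc, rt
Reagents that add atoms: none
Why: Heterogeneous catalytic hydrogenation saturates the only C=C, so both alkene isomers converge, while the ketone and esters stay intact and no controlled stereocentre is made.

Step 7
Reactants: 11 5-[(1S,2S)-2-[(3R)-5-methoxy-3-methyl-5-oxopentyl]-1-methyl-6-oxocyclohexyl]-2-methylpentanoic acid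
Product: 12 5-[(1S,6R)-6-[(3R)-5-methoxy-3-methyl-5-oxopentyl]-1-methyl-2-oxocyclohex-3-en-1-yl]-2-methylpentanoic acid (C5 ketone, C6=C7)
Conditions: IBX (2-iodoxybenzoic acid, 1.5–2 equiv), DMSO/toluene, 70 °C
Reagents that add atoms: none
Why: IBX-mediated α,β-dehydrogenation of the ketone can only give the C6=C7 enone because C10 is quaternary, and limiting the oxidant should stop it before the dienone.

Step 8
Reactants: 12 5-[(1S,6R)-6-[(3R)-5-methoxy-3-methyl-5-oxopentyl]-1-methyl-2-oxocyclohex-3-en-1-yl]-2-methylpentanoic acid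
Product: 13 5-[(1R,3S,4R,6R)-4-[(3R)-5-methoxy-3-methyl-5-oxopentyl]-3-methyl-2-oxo-7-oxabicyclo[4.1.0]heptan-3-yl]-2-methylpentanoic acid (6,7-epoxide on the face of the C10 arm)
Conditions: t-BuOOH (in decane), DBU, CH2Cl2, 0 °C to rt; aq. citric acid
Reagents that add atoms: tert-butyl hydroperoxide, CC(C)(C)OO
Why: Nucleophilic (Weitz–Scheffer) epoxidation of the enone: the peroxide should add axially to C7 anti to the C9 chain, as is usual for 5-substituted cyclohex-2-enones, which puts the oxirane on the face of the C10 arm.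

Step 9
Reactants: 13 5-[(1R,3S,4R,6R)-4-[(3R)-5-methoxy-3-methyl-5-oxopentyl]-3-methyl-2-oxo-7-oxabicyclo[4.1.0]heptan-3-yl]-2-methylpentanoic acid
Product: 15 5-[(1S,4R,6R)-4-hydroxy-6-[(3R)-5-methoxy-3-methyl-5-oxopentyl]-1-methylcyclohex-2-en-1-yl]-2-methylpentanoic acid (C4 epimers), via epoxy hydrazone 14 (not isolated)
Conditions: N2H4·H2O, AcOH, MeOH, 0 °C to rt
Reagents that add atoms: none
Why: Wharton transposition: the epoxy hydrazone opens at C6–O and loses N2, moving the alkene to C5=C6 and leaving the C7–O bond, and so its configuration (cis to the arm), untouched.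

Step 10
Reactants: 15 5-[(1S,4R,6R)-4-hydroxy-6-[(3R)-5-methoxy-3-methyl-5-oxopentyl]-1-methylcyclohex-2-en-1-yl]-2-methylpentanoic acid
Product: 17 methyl (3R)-5-[(1R,8S,12R)-4,8-dimethyl-3-oxo-2-oxabicyclo[6.2.2]dodec-9-en-12-yl]-3-methylpentanoate (C4 epimers), via mixed anhydride 16 (not isolated)
Conditions: 2,4,6-Cl3C6H2COCl, Et3N, THF, rt; then added over 10 h to DMAP, toluene, 90 °C (about 1 mM)
Reagents that add atoms: none
Why: Yamaguchi macrolactonisation acylates the C7 hydroxyl with retention, and because this hydroxyl and the C10 arm are cis on ring B the six-atom bridge can span the 1,4-positions of a boat-like cyclohexene.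

Step 11
Reactants: 17 methyl (3R)-5-[(1R,8S,12R)-4,8-dimethyl-3-oxo-2-oxabicyclo[6.2.2]dodec-9-en-12-yl]-3-methylpentanoate
Product: 20 (1S,4aS,5R,8aR)-5-[(3R)-5-methoxy-3-methyl-5-oxopentyl]-1,4a-dimethyl-1,2,3,4,4a,5,6,8a-octahydronaphthalene-1-carboxylic acid, via bis(silyl ketene acetal) 18 (not isolated), via rearranged silyl ester 19 (not isolated)
Conditions: KN(SiMe3)2 (3 equiv), Me3SiCl/Et3N (premixed, excess), THF, −78 °C to rt; toluene, 80 °C; then 1 M HCl, THF
Reagents that add atoms: none
Why: KN(SiMe3)2 with Me3SiCl present turns both ester α-positions into silyl ketene acetals (18); only the lactone-derived one is part of an allyl vinyl ether (C4=C19–O–C7–C6=C5), and on warming it undergoes a concerted suprafacial [3,3] sigmatropic shift that breaks C7–O, forms C4–C5 and moves the double bond to C6=C7, while the C15 ketene acetal is hydrolysed back to the methyl ester on work-up. The closest known reaction type is the Ireland–Claisen ring contraction of macrocyclic allylic lactones to 2-alkenylcycloalkanecarboxylic acids, which runs through boat-like arrays. Ring A is closed by transannular C4–C5 bond formation, the ten-membered lactone contracting to the six-membered carbocycle (a 6-exo attack of C4 on C5 with respect to the C5=C6 bond). C5 is controlled by C7: the new bond must form on the face that carried the C7 oxygen, which is also the face of the C1–C3 chain, so H5 ends cis to the C10 methyl and the fusion is cis. C4 is controlled by the bridge: C3 has to sit over C10 for ring A to close and C19 has to stay over C6–C7 because it is still bonded to the migrating oxygen, so C19 ends on the ring B side of ring A (cis to C6) and the methyl on the H5 side whichever ketene acetal geometry is present (ring-cis through a boat, ring-trans through a chair), and both C4 epimers of 17 converge. The only selectivities needed are this face at C5 and the configuration at C4, both fixed by the C7–O/C10 tether, and the internal Me3SiCl quench guards against elimination of the lactone enolate to a ketene.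

Step 12
Reactants: 20 (1S,4aS,5R,8aR)-5-[(3R)-5-methoxy-3-methyl-5-oxopentyl]-1,4a-dimethyl-1,2,3,4,4a,5,6,8a-octahydronaphthalene-1-carboxylic acid
Product: 21 (1S,4aR,5S,8aR)-5-[(3R)-5-methoxy-3-methyl-5-oxopentyl]-1,4a-dimethyl-6-oxo-1,2,3,4,4a,5,6,8a-octahydronaphthalene-1-carboxylic acid (C6=C7–C8=O)
Conditions: CrO3, 3,5-dimethylpyrazole, CH2Cl2, −20 °C
Reagents that add atoms: chromium trioxide, O=[Cr](=O)=O
Why: Allylic oxidation with the CrO3–3,5-dimethylpyrazole complex: C8 is the only allylic methylene, and oxygen delivery to the other allyl terminus C6 is hindered by C5 lying between two quaternary carbons, so the 6-en-8-one should dominate, with C9 never exposed to base.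

Step 13
Reactants: 21 (1S,4aR,5S,8aR)-5-[(3R)-5-methoxy-3-methyl-5-oxopentyl]-1,4a-dimethyl-6-oxo-1,2,3,4,4a,5,6,8a-octahydronaphthalene-1-carboxylic acid
Product: 22 (1S,4aR,5S,8aR)-5-[(3R)-5-methoxy-3-methyl-5-oxopentyl]-1,4a-dimethyl-6-oxodecahydronaphthalene-1-carboxylic acid
Conditions: H2 (1 atm), Pd/C, EtOAc, rt
Reagents that add atoms: none
Why: Catalytic hydrogenation of the enone C=C under neutral conditions creates no stereocentre and should not epimerise C9.

Step 14
Reactants: 22 (1S,4aR,5S,8aR)-5-[(3R)-5-methoxy-3-methyl-5-oxopentyl]-1,4a-dimethyl-6-oxodecahydronaphthalene-1-carboxylic acid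
Product: 23 (1S,4aS,5R,8aR)-5-[(3R)-5-methoxy-3-methyl-5-oxopentyl]-1,4a-dimethyl-6-methylidenedecahydronaphthalene-1-carboxylic acid (CNP0260608.1)
Conditions: Zn, CH2Br2, TiCl4 (excess), THF/CH2Cl2, 0 °C to rt
Reagents that add atoms: dibromomethane, BrCBr
Why: Takai–Lombardo methylenation: the non-basic zinc/titanium methylene reagent converts the hindered, enolisable C8 ketone into the exocyclic alkene without epimerising C9, and in excess it should tolerate the free acid and the ester.

**Compound list**

1 | methyl hydrogen (R)-3-methylglutarate, (3R)-5-methoxy-3-methyl-5-oxopentanoic acid | OC(=O)C[C@@H](C)CC(=O)OC | starting material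
2 | methyl (3R)-5-hydroxy-3-methylpentanoate | OCC[C@@H](C)CC(=O)OC | intermediate
3 | methyl (3S)-5-iodo-3-methylpentanoate | ICC[C@@H](C)CC(=O)OC | intermediate
4 | [(3S)-5-methoxy-3-methyl-5-oxopentyl]zinc iodide | COC(=O)C[C@H](C)CC[Zn]I | intermediate (not isolated)
5 | [(3S)-5-methoxy-3-methyl-5-oxopentyl][(trimethylsilyl)methyl]zinc | COC(=O)C[C@H](C)CC[Zn]C[Si](C)(C)C | intermediate
6 | 2-methylcyclohex-2-en-1-one | CC1=CCCCC1=O | starting material
7 | zinc enolate: C5 O-zinc enolate of the conjugate adduct (C5=C10), zinc still carrying the (trimethylsilyl)methyl group | C[Si](C)(C)C[Zn]OC1=C(C)[C@H](CC[C@@H](C)CC(=O)OC)CCC1 | intermediate (not isolated)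
8 | methyl (3R)-3-methyl-5-[(1S,2S)-2-methyl-3-oxo-2-(prop-2-en-1-yl)cyclohexyl]pentanoate (C10 methyl cis to the C9 chain, allyl trans) | O=C1CCC[C@@H](CC[C@@H](C)CC(=O)OC)[C@]1(C)CC=C | intermediate
9 | 2-methylbut-3-enoic acid (racemic) | C=CC(C)C(=O)O | starting material
10 | (3E)-5-[(1S,2S)-2-[(3R)-5-methoxy-3-methyl-5-oxopentyl]-1-methyl-6-oxocyclohexyl]-2-methylpent-3-enoic acid (C4 epimers) | O=C1CCC[C@@H](CC[C@@H](C)CC(=O)OC)[C@]1(C)C/C=C/C(C)C(=O)O | intermediate
11 | 5-[(1S,2S)-2-[(3R)-5-methoxy-3-methyl-5-oxopentyl]-1-methyl-6-oxocyclohexyl]-2-methylpentanoic acid (C4 epimers) | O=C1CCC[C@@H](CC[C@@H](C)CC(=O)OC)[C@]1(C)CCCC(C)C(=O)O | intermediate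
12 | 5-[(1S,6R)-6-[(3R)-5-methoxy-3-methyl-5-oxopentyl]-1-methyl-2-oxocyclohex-3-en-1-yl]-2-methylpentanoic acid (C4 epimers) | O=C1C=CC[C@@H](CC[C@@H](C)CC(=O)OC)[C@]1(C)CCCC(C)C(=O)O | intermediate
13 | 5-[(1R,3S,4R,6R)-4-[(3R)-5-methoxy-3-methyl-5-oxopentyl]-3-methyl-2-oxo-7-oxabicyclo[4.1.0]heptan-3-yl]-2-methylpentanoic acid (C4 epimers) | O=C1[C@@H]2O[C@@H]2C[C@@H](CC[C@@H](C)CC(=O)OC)[C@]1(C)CCCC(C)C(=O)O | intermediate
14 | C5 hydrazone of epoxy ketone 13 | NN=C1[C@@H]2O[C@@H]2C[C@@H](CC[C@@H](C)CC(=O)OC)[C@]1(C)CCCC(C)C(=O)O | intermediate (not isolated)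
15 | 5-[(1S,4R,6R)-4-hydroxy-6-[(3R)-5-methoxy-3-methyl-5-oxopentyl]-1-methylcyclohex-2-en-1-yl]-2-methylpentanoic acid (7-OH cis to the C10 arm; C4 epimers) | O[C@H]1C=C[C@@](C)(CCCC(C)C(=O)O)[C@H](CC[C@@H](C)CC(=O)OC)C1 | intermediate
16 | mixed anhydride of 15 with 2,4,6-trichlorobenzoic acid | O[C@H]1C=C[C@@](C)(CCCC(C)C(=O)OC(=O)c2c(Cl)cc(Cl)cc2Cl)[C@H](CC[C@@H](C)CC(=O)OC)C1 | intermediate (not isolated)
17 | methyl (3R)-5-[(1R,8S,12R)-4,8-dimethyl-3-oxo-2-oxabicyclo[6.2.2]dodec-9-en-12-yl]-3-methylpentanoate (bridged ten-membered lactone, C19 acyl on O–C7, C5=C6; C4 epimers) | O=C1O[C@H]2C=C[C@@](C)(CCCC1C)[C@H](CC[C@@H](C)CC(=O)OC)C2 | intermediate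
18 | bis(trimethylsilyl ketene acetal) of 17: ring ketene acetal C4=C19(OSiMe3)–O–C7 and side-chain methyl trimethylsilyl ketene acetal C14=C15 | C[Si](C)(C)OC1=C(C)CCC[C@]2(C)C=C[C@H](O1)C[C@H]2CC[C@@H](C)C=C(OC)O[Si](C)(C)C | intermediate (not isolated)
19 | trimethylsilyl ester of 20 with the C15 ester still as its methyl trimethylsilyl ketene acetal | C1C=C[C@@H]2[C@@](C)(CCC[C@]2(C)C(=O)O[Si](C)(C)C)[C@@H]1CC[C@@H](C)C=C(OC)O[Si](C)(C)C | intermediate (not isolated)
20 | (1S,4aS,5R,8aR)-5-[(3R)-5-methoxy-3-methyl-5-oxopentyl]-1,4a-dimethyl-1,2,3,4,4a,5,6,8a-octahydronaphthalene-1-carboxylic acid (cis-fused 17-nor-6-ene acid) | C1C=C[C@@H]2[C@@](C)(CCC[C@]2(C)C(=O)O)[C@@H]1CC[C@@H](C)CC(=O)OC | intermediate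
21 | (1S,4aR,5S,8aR)-5-[(3R)-5-methoxy-3-methyl-5-oxopentyl]-1,4a-dimethyl-6-oxo-1,2,3,4,4a,5,6,8a-octahydronaphthalene-1-carboxylic acid | O=C1C=C[C@@H]2[C@@](C)(CCC[C@]2(C)C(=O)O)[C@@H]1CC[C@@H](C)CC(=O)OC | intermediate
22 | (1S,4aR,5S,8aR)-5-[(3R)-5-methoxy-3-methyl-5-oxopentyl]-1,4a-dimethyl-6-oxodecahydronaphthalene-1-carboxylic acid | O=C1CC[C@@H]2[C@@](C)(CCC[C@]2(C)C(=O)O)[C@@H]1CC[C@@H](C)CC(=O)OC | intermediate
23 | (1S,4aS,5R,8aR)-5-[(3R)-5-methoxy-3-methyl-5-oxopentyl]-1,4a-dimethyl-6-methylidenedecahydronaphthalene-1-carboxylic acid; labdane descriptors 4S,5R,9R,10S,13R | C=C1CC[C@@H]2[C@@](C)(CCC[C@]2(C)C(=O)O)[C@@H]1CC[C@@H](C)CC(=O)OC | target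

**Count**

Total steps: 14. Longest linear sequence: 14 steps (1 to 23; 6 and 9 are purchased and enter at steps 4 and 5).

**The three steps most likely to fail**

Step 11, the ring contraction. Three processes may go wrong. The more accessible α-CH2 of the C15 methyl ester is deprotonated before the hindered C4–H, so ester condensation can compete before silylation. The lactone enolate may open by elimination to a ketene and the C7 alkoxide. The bridged boat array may only be reached at temperatures where the ketene acetal decays.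

The fallback sets out from 17 and comes back at 20; it removes the enolisable spectator and restores it afterwards. Me3SnOH in 1,2-dichloroethane at 70 °C should cleave only the unhindered methyl ester and give the bridged lactone carboxylic acid F1. With KN(SiMe3)2 (2.2 equiv, THF, −78 °C) the carboxylate forms first and is not enolised, so the second equivalent can only remove H4. Me3SiCl then gives the ring silyl ketene acetal trimethylsilyl ester F2, which on warming should rearrange to the bis(trimethylsilyl) ester F3 and on acidic work-up give the diacid F4. Fischer esterification (MeOH, cat. H2SO4, rt) should esterify only the unhindered C15 acid, since the tertiary neopentyl-type C19 acid is inert under these conditions, and this returns 20.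

Step 10, the lactonisation. Closure needs the C7 oxygen and the C10 arm both pseudo-axial on a boat-like ring B, so intermolecular acylation (diolide and oligomer formation) may outrun ring closure, and acyl transfer to the hindered allylic hydroxyl may be slow.

The fallback sets out from 15 and comes back at 17; it activates the alcohol instead of the acid and closes the ring by displacement with inversion. Dess–Martin periodinane oxidises the allylic alcohol to the enone acid F5. Luche reduction (NaBH4, CeCl3·7H2O, MeOH, −78 °C) should deliver hydride axially and give the 7-epi hydroxy acid F6, with the hydroxyl cis to the C9 chain. Mitsunobu macrolactonisation (PPh3, DIAD, toluene, slow addition at high dilution) then lets the carboxylate attack C7 from the face of the arm, which inverts C7 and gives 17.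

Step 4, the conjugate addition and allylation. The α-methyl enone is a sluggish acceptor and the mixed, functionalised diorganozinc is less reactive than simple dialkylzincs, so addition may be slow and ligand control incomplete. Lithium iodide carried over from the preparation of 5 could erode the selectivity further, and transfer of the silylmethyl group could compete. Because C13 is fixed, any erosion at C9 would appear as diastereomers that are hard to separate. Proton transfer during allylation could also scramble the enolate.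

The fallback sets out from 3 and comes back at 8; it gives up the economy of the mixed reagent for a salt-free homoleptic dialkylzinc and builds the quaternary centre in two stages on the best-behaved acceptor. Iodine–zinc exchange (Et2Zn neat, CuI cat., 50 °C; EtI and excess Et2Zn removed in vacuo; two molecules of 3 per zinc) gives bis[(3S)-5-methoxy-3-methyl-5-oxopentyl]zinc F7. The same copper–phosphoramidite system adds F7 to cyclohex-2-enone to give the alkylzinc enolate F8, which is methylated in the flask (MeI, DMPU) to the 2-methyl ketone F9 (C10 epimers are of no consequence). Me3SiCl, NaI and Et3N in MeCN give the more substituted silyl enol ether F10. Tsuji allylation of this silyl enol ether (Pd2(dba)3, dppe, allyl methyl carbonate, THF) should bring in the allyl group anti to the C9 chain and give 8.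

**Further compounds**

F1 | step 11 | (3R)-5-[(1R,8S,12R)-4,8-dimethyl-3-oxo-2-oxabicyclo[6.2.2]dodec-9-en-12-yl]-3-methylpentanoic acid (lactone 17 with C15 as the free acid) | O=C1O[C@H]2C=C[C@@](C)(CCCC1C)[C@H](CC[C@@H](C)CC(=O)O)C2
F2 | step 11 | ring trimethylsilyl ketene acetal of F1 as its C15 trimethylsilyl ester | C[Si](C)(C)OC1=C(C)CCC[C@]2(C)C=C[C@H](O1)C[C@H]2CC[C@@H](C)CC(=O)O[Si](C)(C)C
F3 | step 11 | bis(trimethylsilyl) ester of diacid F4 | C1C=C[C@@H]2[C@@](C)(CCC[C@]2(C)C(=O)O[Si](C)(C)C)[C@@H]1CC[C@@H](C)CC(=O)O[Si](C)(C)C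
F4 | step 11 | (1S,4aS,5R,8aR)-5-[(3R)-4-carboxy-3-methylbutyl]-1,4a-dimethyl-1,2,3,4,4a,5,6,8a-octahydronaphthalene-1-carboxylic acid (C15, C19 diacid) | C1C=C[C@@H]2[C@@](C)(CCC[C@]2(C)C(=O)O)[C@@H]1CC[C@@H](C)CC(=O)O
F5 | step 10 | 5-[(1S,6R)-6-[(3R)-5-methoxy-3-methyl-5-oxopentyl]-1-methyl-4-oxocyclohex-2-en-1-yl]-2-methylpentanoic acid (C7 ketone, C5=C6) | O=C1C=C[C@@](C)(CCCC(C)C(=O)O)[C@H](CC[C@@H](C)CC(=O)OC)C1
F6 | step 10 | 5-[(1S,4S,6R)-4-hydroxy-6-[(3R)-5-methoxy-3-methyl-5-oxopentyl]-1-methylcyclohex-2-en-1-yl]-2-methylpentanoic acid (7-epimer of 15) | O[C@@H]1C=C[C@@](C)(CCCC(C)C(=O)O)[C@H](CC[C@@H](C)CC(=O)OC)C1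
F7 | step 4 | bis[(3S)-5-methoxy-3-methyl-5-oxopentyl]zinc | COC(=O)C[C@H](C)CC[Zn]CC[C@@H](C)CC(=O)OC
F8 | step 4 | alkylzinc enolate of methyl (3R)-3-methyl-5-[(1S)-3-oxocyclohexyl]pentanoate | COC(=O)C[C@H](C)CC[Zn]OC1=C[C@H](CC[C@@H](C)CC(=O)OC)CCC1
F9 | step 4 | methyl (3R)-3-methyl-5-[(1S)-2-methyl-3-oxocyclohexyl]pentanoate (C10 epimers) | O=C1CCC[C@@H](CC[C@@H](C)CC(=O)OC)C1C
F10 | step 4 | methyl (3R)-3-methyl-5-[(1S)-2-methyl-3-[(trimethylsilyl)oxy]cyclohex-2-en-1-yl]pentanoate | C[Si](C)(C)OC1=C(C)[C@H](CC[C@@H](C)CC(=O)OC)CCC1
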